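**Plan**
- Cuts, upper unit first: C2–C1' (ring B put on as a C-aryl "glycoside"), then C3–C4 and O1–C2 of ring C (lactol from an o-quinone methide and (benzyloxy)acetaldehyde), then the C4–C6 inter-unit bond (aryllithium plus ring A aldehyde); the lower unit is cut the same way, plus its C4–O bond.
- Enabling feature: C4 of the upper ring C is benzhydrylic and ortho to the phenolic oxygen O1 on C8a of ring A, so a C4 carbinol loses water across O1–C8a–C4a–C4 to an o-quinone methide; C2–C3 is a glycolaldehyde unit, so ring C is a pyranose whose anomeric carbon C2 carries ring B.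
- Forward order: ring A aldehyde → salicyl alcohol → lower ring C (annulation, arylation) → C4 hydroxylation, silylation, C6 bromination → union with a second ring A aldehyde to an o-hydroxybenzhydrol → upper ring C (key step) → arylation → deprotection.
- Stereochemistry: C3 of both units and the upper C4 come from one (S)-diarylprolinol silyl ether catalyst; both C2 centres from axial aryl delivery cis to 3-OBn; the lower C4 from trans attack of water on the DDQ-derived cation.

Key step: step 11

Remark: β-aryl o-quinone methides are taken to react as the (E)-isomers; flavan numbering is used throughout, and dimers are described as 2,3-cis/4β because some CIP letters change with the protecting groups without change of geometry (the SMILES are definitive).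

**Step 1**
Reactants: 1 2,3,4-trihydroxybenzaldehyde
Product: 2 3,4-bis(benzyloxy)-2-hydroxybenzaldehyde
Conditions: BnBr (2.1 equiv), K2CO3 (2.2 equiv), DMF, 0 °C to rt
Reagents that add atoms: benzyl bromide, BrCc1ccccc1
Why: Williamson etherification; the 2-hydroxyl is hydrogen-bonded to the formyl group and is the least nucleophilic, so benzylation should stop at O3 and O4.

**Step 2**
Reactants: 2 3,4-bis(benzyloxy)-2-hydroxybenzaldehyde
Product: 3 [3,4-bis(benzyloxy)-2-hydroxyphenyl]methanol
Conditions: NaBH4, THF/MeOH, 0 °C; neutral aqueous work-up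
Reagents that add atoms: none
Why: Hydride reduction of the aldehyde gives the salicyl alcohol without touching the benzyl ethers, and the neutral work-up keeps the acid-sensitive benzylic alcohol from ionising.

**Step 3**
Reactants: 3 [3,4-bis(benzyloxy)-2-hydroxyphenyl]methanol; 4 (benzyloxy)acetaldehyde
Product: 7 (3R)-3,7,8-tris(benzyloxy)chroman-2-ol (C2 anomer mixture), via o-quinone methide 5 (not isolated), via hydroxy aldehyde 6 (not isolated)
Conditions: (S)-2-[diphenyl(trimethylsilyloxy)methyl]pyrrolidine (20 mol %), PhCO2H (20 mol %), 4 (3 equiv), CHCl3, 40 °C, slow addition of 3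
Reagents that add atoms: none
Why: Proposed new method: the closest known reaction type is the aminocatalytic formal [4+2] annulation of aldehydes with o-quinone methides made in situ from β-aryl precursors, extended here to an unsubstituted methide carbon released by acid-promoted dehydration of a salicyl alcohol; the carboxylic acid should ionise the benzylic C–O bond of 3, which lies ortho to the phenol and para to a benzyloxy group, to give methide 5 (stabilised as a vinylogous ester by its 3-benzyloxy group and held reversibly by the amine as a Mannich base), the (E)-enamine of 4 should attack the exocyclic CH2 through the face left open by the diphenyl(silyloxy)methyl group and so set C3 as R (same topicity as diarylprolinol silyl ether Michael additions of alkoxyacetaldehydes to nitroalkenes), and hydrolysis followed by 6-exo-trig hemiacetalisation locks C3 in a lactol that no longer enolises.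

**Step 4**
Reactants: 8 [3,4-bis(benzyloxy)phenyl]boronic acid
Product: 9 potassium [3,4-bis(benzyloxy)phenyl]trifluoroborate
Conditions: KHF2 (4 equiv), MeOH/H2O, rt
Reagents that add atoms: potassium hydrogen difluoride, F[H-]F.[K+]
Why: Standard conversion of a boronic acid into its air-stable trifluoroborate salt.

**Step 5**
Reactants: 7 (3R)-3,7,8-tris(benzyloxy)chroman-2-ol
Product: 10 (3R)-3,7,8-tris(benzyloxy)chroman-2-yl acetate (anomer mixture)
Conditions: Ac2O, Et3N, DMAP (cat.), CH2Cl2, 0 °C
Reagents that add atoms: acetic anhydride, CC(=O)OC(C)=O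
Why: Acylation of the hemiacetal hydroxyl gives an anomeric acetate, a leaving group for oxocarbenium formation.

**Step 6**
Reactants: 10 (3R)-3,7,8-tris(benzyloxy)chroman-2-yl acetate; 9 potassium [3,4-bis(benzyloxy)phenyl]trifluoroborate
Product: 11 (2R,3R)-3,7,8-tris(benzyloxy)-2-[3,4-bis(benzyloxy)phenyl]chromane (2,3-cis)
Conditions: BF3·OEt2 (3 equiv), MeCN/CH2Cl2, −40 to −10 °C
Reagents that add atoms: none
Why: Lewis-acid substitution of an anomeric acetate by an aryltrifluoroborate (acetal–trifluoroborate coupling, C-aryl glycosylation type): the aryl group should be delivered axially to the half-chair O1=C2 oxocarbenium ion with 3-OBn pseudo-equatorial, anti to pseudo-axial H-3, which places ring B cis to 3-OBn (2R) under kinetic control.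

**Step 7**
Reactants: 11 (2R,3R)-3,7,8-tris(benzyloxy)-2-[3,4-bis(benzyloxy)phenyl]chromane
Product: 12 (2R,3R,4S)-3,7,8-tris(benzyloxy)-2-[3,4-bis(benzyloxy)phenyl]chroman-4-ol (2,3-cis-3,4-trans, 4β-OH)
Conditions: DDQ (2 equiv), CH2Cl2/H2O (20:1), rt
Reagents that add atoms: water, O
Why: DDQ abstracts hydride from benzylic C4 (benzylic C–H oxidation; the cation is stabilised by O1 and by 7-OBn para to C4a) and water should add to the cation anti to the axial 3-OBn group, giving the 4β-alcohol.

**Step 8**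
Reactants: 12 the 4β-alcohol
Product: 13 4-O-tert-butyldimethylsilyl ether of 12 (CIP 2R,3S,4S, geometry unchanged)
Conditions: TBSOTf, 2,6-lutidine, CH2Cl2, −78 to 0 °C
Reagents that add atoms: tert-butyldimethylsilyl trifluoromethanesulfonate, CC(C)(C)[Si](C)(C)OS(=O)(=O)C(F)(F)F
Why: Silylation of the hindered axial benzylic alcohol with a silyl triflate; the bulky silyl ether is a poor leaving group under the carboxylic acid and Lewis acid of the later steps and is removed by fluoride.

**Step 9**
Reactants: 13 the silyl ether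
Product: 14 6-bromo derivative of 13
Conditions: NBS (1.05 equiv), CH2Cl2, −40 to 0 °C, dark
Reagents that add atoms: N-bromosuccinimide, O=C1CCC(=O)N1Br
Why: Electrophilic aromatic bromination should go to C6 of ring A, para to O1 and ortho to 7-OBn, which is more activated than C5 or any position of ring B.

**Step 10**
Reactants: 14 the aryl bromide; 2 3,4-bis(benzyloxy)-2-hydroxybenzaldehyde
Product: 17 [3,4-bis(benzyloxy)-2-hydroxyphenyl](C6 of unit 13)methanol (o-hydroxybenzhydrol, carbinol epimer mixture), via aryllithium 15 (not isolated), via sodium phenoxide 16 (not isolated)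
Conditions: 14, n-BuLi (1.05 equiv), THF, −78 °C; separately 2 (1.3 equiv), NaH (1.3 equiv), THF, 0 °C; phenoxide solution added at −78 °C, then to −40 °C; H2O
Reagents that add atoms: none
Why: Bromine–lithium exchange followed by 1,2-addition of aryllithium 15 to the aldehyde of the pre-formed sodium phenoxide 16 (the standard route to o-hydroxybenzhydryl alcohols from salicylaldehydes and aryl organometallics) forges the C4–C6 inter-unit bond; the dianionic adduct has no leaving group and stays at the carbinol stage, and the uncontrolled carbinol centre becomes trigonal in step 11.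

**Step 11**
Reactants: 17 the o-hydroxybenzhydrol; 4 (benzyloxy)acetaldehyde
Product: 20 upper ring C lactol, 3,7,8-tris(benzyloxy)-4-(C6 of unit 13)chroman-2-ol (3,4-trans, 4β-aryl, C2 anomer mixture), via o-quinone methide 18 (not isolated), via hydroxy aldehyde 19 (not isolated)
Conditions: (S)-2-[diphenyl(trimethylsilyloxy)methyl]pyrrolidine (20 mol %), PhCO2H (20 mol %), 4 (3 equiv), CHCl3, rt to 40 °C
Reagents that add atoms: none
Why: The carboxylic acid promotes loss of the benzhydrylic hydroxyl of 17, assisted by the ortho phenol oxygen O1 and by 7-OBn para to C4a, so that dehydration across O1–C8a–C4a–C4 gives the (E)-o-quinone methide 18 from both carbinol epimers, and the (E)-enamine from 4 and the catalyst adds through its unshielded face to C4 (Michael addition driven by rearomatisation of ring A), iminium hydrolysis then giving the syn aldehyde 19. The closest known reaction type is the aminocatalytic formal [4+2] annulation of aldehydes with o-quinone methides generated in situ, together with amine/Brønsted acid catalysis that uses o-hydroxybenzhydryl alcohols as the methide source and diarylprolinol silyl ether Michael additions of alkoxyacetaldehydes. Ring C closes by 6-exo-trig addition of the phenol oxygen O1 to the aldehyde carbon C2 (hemiacetalisation), so that C3–C4 and O1–C2 are made in one operation from a benzhydrol and a two-carbon aldehyde. C3 is set by the catalyst (enamine face shielded by the diphenyl(silyloxy)methyl group) and C4 by the synclinal approach to the (E)-methide that leads to the syn adduct, i.e. the 3,4-trans lactol with the 4β-aryl group, which is also the thermodynamically preferred C3 epimer. The step needs chemoselective ionisation (only this carbinol has an ortho phenol and a hydroxyl leaving group, and the lower C4 silyl ether should not ionise under a carboxylic acid), C-attack at C4 instead of amine or oxygen addition (both reversible), and catalyst over substrate control, which the distance of the lower-unit stereocentres from C4 should secure.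

**Step 12**
Reactants: 20 the upper ring C lactol
Product: 21 anomeric acetate of 20
Conditions: Ac2O, Et3N, DMAP (cat.), CH2Cl2, 0 °C
Reagents that add atoms: acetic anhydride, CC(=O)OC(C)=O
Why: Acylation of the hemiacetal hydroxyl gives the anomeric acetate needed for oxocarbenium formation.

**Step 13**
Reactants: 21 the anomeric acetate; 9 potassium [3,4-bis(benzyloxy)phenyl]trifluoroborate
Product: 22 fully protected dimer (both units 2R, 2,3-cis; upper 4β-aryl to lower C6; lower 4β-OTBS; ten benzyl ethers)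
Conditions: BF3·OEt2 (3 equiv), MeCN/CH2Cl2, −45 to −20 °C
Reagents that add atoms: none
Why: Same acetal–trifluoroborate C-arylation as step 6: in the half-chair oxocarbenium ion with 3-OBn and the 4-aryl group both pseudo-equatorial, axial delivery anti to H-3 comes from the α-face, cis to 3-OBn and trans to the 4β-aryl group, so ring B should end 2,3-cis (2R); benzyl-protected flavans do not ring-open at C2 under these conditions, so the kinetic product should persist.

**Step 14**
Reactants: 22 the protected dimer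
Product: 23 the lower-unit 4β-alcohol (deca-O-benzyl ether of the target)
Conditions: TBAF, THF, 0 °C to rt
Reagents that add atoms: none
Why: Fluoride cleavage of the silyl ether frees the lower 4β-hydroxyl without touching benzyl ethers or stereocentres.

**Step 15**
Reactants: 23 the deca-O-benzyl ether
Product: 24 target, CNP0143773.2
Conditions: H2 (1 atm), Pd(OH)2/C, THF/MeOH, rt, short reaction time, filtration under argon
Reagents that add atoms: none
Why: Catalytic hydrogenolysis of the ten benzyl ethers (eight aryl, two alkyl); these should cleave faster than the ring C benzylic C–O bonds at C2 and C4, so brief neutral conditions should leave both rings C and the lower 4β-hydroxyl intact.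

**Compound list**
1 | 2,3,4-trihydroxybenzaldehyde | O=Cc1ccc(O)c(O)c1O | starting material
2 | 3,4-bis(benzyloxy)-2-hydroxybenzaldehyde | O=Cc1ccc(OCc2ccccc2)c(OCc2ccccc2)c1O | intermediate
3 | [3,4-bis(benzyloxy)-2-hydroxyphenyl]methanol | OCc1ccc(OCc2ccccc2)c(OCc2ccccc2)c1O | intermediate
4 | (benzyloxy)acetaldehyde | O=CCOCc1ccccc1 | starting material
5 | 2,3-bis(benzyloxy)-6-methylidenecyclohexa-2,4-dien-1-one (o-quinone methide, not isolated) | C=C1C=CC(OCc2ccccc2)=C(OCc2ccccc2)C1=O | intermediate
6 | (R)-2-(benzyloxy)-3-[3,4-bis(benzyloxy)-2-hydroxyphenyl]propanal (not isolated) | O=C[C@H](OCc1ccccc1)Cc1ccc(OCc2ccccc2)c(OCc2ccccc2)c1O | intermediate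
7 | (3R)-3,7,8-tris(benzyloxy)chroman-2-ol, anomer mixture | OC1Oc2c(ccc(OCc3ccccc3)c2OCc2ccccc2)C[C@H]1OCc1ccccc1 | intermediate
8 | [3,4-bis(benzyloxy)phenyl]boronic acid | OB(O)c1ccc(OCc2ccccc2)c(OCc2ccccc2)c1 | starting material
9 | potassium [3,4-bis(benzyloxy)phenyl]trifluoroborate | [K+].F[B-](F)(F)c1ccc(OCc2ccccc2)c(OCc2ccccc2)c1 | intermediate
10 | (3R)-3,7,8-tris(benzyloxy)chroman-2-yl acetate, anomer mixture | CC(=O)OC1Oc2c(ccc(OCc3ccccc3)c2OCc2ccccc2)C[C@H]1OCc1ccccc1 | intermediate
11 | (2R,3R)-3,7,8-tris(benzyloxy)-2-[3,4-bis(benzyloxy)phenyl]chromane (2,3-cis) | C(c1ccccc1)Oc1ccc([C@H]2Oc3c(ccc(OCc4ccccc4)c3OCc3ccccc3)C[C@H]2OCc2ccccc2)cc1OCc1ccccc1 | intermediate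
12 | (2R,3R,4S)-3,7,8-tris(benzyloxy)-2-[3,4-bis(benzyloxy)phenyl]chroman-4-ol (2,3-cis-3,4-trans) | C(c1ccccc1)Oc1ccc([C@H]2Oc3c(ccc(OCc4ccccc4)c3OCc3ccccc3)[C@H](O)[C@H]2OCc2ccccc2)cc1OCc1ccccc1 | intermediate
13 | 4-O-tert-butyldimethylsilyl ether of 12 | C(c1ccccc1)Oc1ccc([C@H]2Oc3c(ccc(OCc4ccccc4)c3OCc3ccccc3)[C@H](O[Si](C)(C)C(C)(C)C)[C@H]2OCc2ccccc2)cc1OCc1ccccc1 | intermediate
14 | 6-bromo derivative of 13 | C(c1ccccc1)Oc1ccc([C@H]2Oc3c(cc(Br)c(OCc4ccccc4)c3OCc3ccccc3)[C@H](O[Si](C)(C)C(C)(C)C)[C@H]2OCc2ccccc2)cc1OCc1ccccc1 | intermediate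
15 | 6-lithio derivative of 13 (not isolated) | C(c1ccccc1)Oc1ccc([C@H]2Oc3c(cc([Li])c(OCc4ccccc4)c3OCc3ccccc3)[C@H](O[Si](C)(C)C(C)(C)C)[C@H]2OCc2ccccc2)cc1OCc1ccccc1 | intermediate
16 | sodium 2,3-bis(benzyloxy)-6-formylphenoxide (not isolated) | O=Cc1ccc(OCc2ccccc2)c(OCc2ccccc2)c1[O-].[Na+] | intermediate
17 | [3,4-bis(benzyloxy)-2-hydroxyphenyl](C6 of unit 13)methanol, carbinol epimer mixture | OC(c5cc6c(c(OCc7ccccc7)c5OCc5ccccc5)O[C@H](c5ccc(OCc7ccccc7)c(OCc7ccccc7)c5)[C@H](OCc5ccccc5)[C@H]6O[Si](C)(C)C(C)(C)C)c1ccc(OCc2ccccc2)c(OCc2ccccc2)c1O | intermediate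
18 | (E)-2,3-bis(benzyloxy)-6-[(C6 of unit 13)methylidene]cyclohexa-2,4-dien-1-one (o-quinone methide, not isolated) | O=C1/C(=C/c5cc6c(c(OCc7ccccc7)c5OCc5ccccc5)O[C@H](c5ccc(OCc7ccccc7)c(OCc7ccccc7)c5)[C@H](OCc5ccccc5)[C@H]6O[Si](C)(C)C(C)(C)C)C=CC(OCc2ccccc2)=C1OCc1ccccc1 | intermediate
19 | syn-2-(benzyloxy)-3-[3,4-bis(benzyloxy)-2-hydroxyphenyl]-3-(C6 of unit 13)propanal (not isolated) | O=C[C@H](OCc1ccccc1)[C@@H](c5cc6c(c(OCc7ccccc7)c5OCc5ccccc5)O[C@H](c5ccc(OCc7ccccc7)c(OCc7ccccc7)c5)[C@H](OCc5ccccc5)[C@H]6O[Si](C)(C)C(C)(C)C)c1ccc(OCc2ccccc2)c(OCc2ccccc2)c1O | intermediate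
20 | 3,7,8-tris(benzyloxy)-4-(C6 of unit 13)chroman-2-ol, 3,4-trans, 4β-aryl, anomer mixture | OC1Oc2c(ccc(OCc3ccccc3)c2OCc2ccccc2)[C@H](c5cc6c(c(OCc7ccccc7)c5OCc5ccccc5)O[C@H](c5ccc(OCc7ccccc7)c(OCc7ccccc7)c5)[C@H](OCc5ccccc5)[C@H]6O[Si](C)(C)C(C)(C)C)[C@H]1OCc1ccccc1 | intermediate
21 | anomeric acetate of 20 | CC(=O)OC1Oc2c(ccc(OCc3ccccc3)c2OCc2ccccc2)[C@H](c5cc6c(c(OCc7ccccc7)c5OCc5ccccc5)O[C@H](c5ccc(OCc7ccccc7)c(OCc7ccccc7)c5)[C@H](OCc5ccccc5)[C@H]6O[Si](C)(C)C(C)(C)C)[C@H]1OCc1ccccc1 | intermediate
22 | protected dimer: upper unit 11 joined 4β to C6 of lower unit 13 | C(c1ccccc1)Oc1ccc([C@H]2Oc3c(ccc(OCc4ccccc4)c3OCc3ccccc3)[C@H](c5cc6c(c(OCc7ccccc7)c5OCc5ccccc5)O[C@H](c5ccc(OCc7ccccc7)c(OCc7ccccc7)c5)[C@H](OCc5ccccc5)[C@H]6O[Si](C)(C)C(C)(C)C)[C@H]2OCc2ccccc2)cc1OCc1ccccc1 | intermediate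
23 | deca-O-benzyl ether of the target (lower 4β-OH free) | C(c1ccccc1)Oc1ccc([C@H]2Oc3c(ccc(OCc4ccccc4)c3OCc3ccccc3)[C@H](c5cc6c(c(OCc7ccccc7)c5OCc5ccccc5)O[C@H](c5ccc(OCc7ccccc7)c(OCc7ccccc7)c5)[C@H](OCc5ccccc5)[C@H]6O)[C@H]2OCc2ccccc2)cc1OCc1ccccc1 | intermediate
24 | CNP0143773.2, (2R,3R,4S)-flavan-3,7,8,3',4'-pentaol joined 4β to C6 of (2R,3R,4S)-flavan-3,4,7,8,3',4'-hexaol | Oc1ccc([C@H]2Oc3c(ccc(O)c3O)[C@H](c3cc4c(c(O)c3O)O[C@H](c3ccc(O)c(O)c3)[C@H](O)[C@H]4O)[C@H]2O)cc1O | target

**Totals**
Total step count: 15. Longest linear sequence: 14 (steps 1–3 and 5–15).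

**Steps most likely to fail**

Step 3 (proposed new method). The unsubstituted methide may oligomerise, or alkylate the electron-rich ring of unreacted 3, faster than the enamine traps it, and the single stereocentre at C3 may erode by enolisation before the lactol closes. The fallback uses known chemistry, sets out from 2 and comes back at 7. Silylation of 2 (TBSCl, imidazole, DMF) should give 3,4-bis(benzyloxy)-2-(tert-butyldimethylsilyloxy)benzaldehyde F1. NaBH4 (MeOH, 0 °C) then gives [3,4-bis(benzyloxy)-2-(tert-butyldimethylsilyloxy)phenyl]methanol F2, and CBr4/PPh3 (CH2Cl2, 0 °C) gives 3,4-bis(benzyloxy)-2-(tert-butyldimethylsilyloxy)benzyl bromide F3. Acylation of (S)-4-benzyloxazolidin-2-one (n-BuLi, benzyloxyacetyl chloride) gives (S)-4-benzyl-3-[(benzyloxy)acetyl]oxazolidin-2-one F4. Its sodium enolate (NaN(SiMe3)2, THF, −78 °C) is alkylated by F3 anti to the 4-benzyl group of the chelated Z-enolate (Evans glycolate alkylation) to give (S)-4-benzyl-3-[(R)-2-(benzyloxy)-3-[3,4-bis(benzyloxy)-2-(tert-butyldimethylsilyloxy)phenyl]propanoyl]oxazolidin-2-one F5. TBAF frees the phenoxide, which cleaves the imide intramolecularly to (3R)-3,7,8-tris(benzyloxy)chroman-2-one F6, and i-Bu2AlH (CH2Cl2, −78 °C) reduces the lactone to lactol 7.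

Step 11 (key step). Conjugate addition to the hindered, doubly aryl-flanked methide may be too slow, so that self-condensation of the methide or acid-induced decomposition of the carbinol takes over, or the facial selectivity may be low. The fallback forms the inter-unit bond last by cationic flavan coupling; it sets out from 12 and 13 and comes back at 22, bypassing steps 9 to 13. Acetylation of 12 (Ac2O, pyridine, DMAP) gives (2R,3S,4S)-3,7,8-tris(benzyloxy)-2-[3,4-bis(benzyloxy)phenyl]chroman-4-yl acetate F7. Me3SiOTf (CH2Cl2, −78 °C) ionises the acetate in the presence of excess 13 (recovered); C6 of 13 should attack the C4 cation trans to 3-OBn, while the silyl ether of 13 stays un-ionised, to give 22.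

Step 13. Facial selectivity in the aryl transfer may be insufficient, or the lower silyl ether may ionise under BF3·OEt2. The fallback sets C2 in an open chain and closes ring C by SN2; it sets out from 20 and comes back at 22. 3,4-Bis(benzyloxy)phenyllithium F8 (from commercial 4-bromo-1,2-bis(benzyloxy)benzene and n-BuLi; 3 equiv, THF, −78 °C) adds to the open aldehyde form of 20 under Felkin–Anh (non-chelation) control to give the anti carbinol 1-[3,4-bis(benzyloxy)phenyl]-2-(benzyloxy)-3-[3,4-bis(benzyloxy)-2-hydroxyphenyl]-3-(C6 of unit 13)propan-1-ol F9. Mitsunobu cyclisation (PPh3, DIAD, THF, 0 °C) displaces the C2 hydroxyl by the phenol oxygen O1 with inversion to give 22.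

**Further compounds**
F1 | step 3 | 3,4-bis(benzyloxy)-2-(tert-butyldimethylsilyloxy)benzaldehyde | O=Cc1ccc(OCc2ccccc2)c(OCc2ccccc2)c1O[Si](C)(C)C(C)(C)C
F2 | step 3 | [3,4-bis(benzyloxy)-2-(tert-butyldimethylsilyloxy)phenyl]methanol | OCc1ccc(OCc2ccccc2)c(OCc2ccccc2)c1O[Si](C)(C)C(C)(C)C
F3 | step 3 | 3,4-bis(benzyloxy)-2-(tert-butyldimethylsilyloxy)benzyl bromide | BrCc1ccc(OCc2ccccc2)c(OCc2ccccc2)c1O[Si](C)(C)C(C)(C)C
F4 | step 3 | (S)-4-benzyl-3-[(benzyloxy)acetyl]oxazolidin-2-one | O=C(COCc1ccccc1)N1C(=O)OC[C@@H]1Cc1ccccc1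
F5 | step 3 | (S)-4-benzyl-3-[(R)-2-(benzyloxy)-3-[3,4-bis(benzyloxy)-2-(tert-butyldimethylsilyloxy)phenyl]propanoyl]oxazolidin-2-one | O=C([C@H](OCc1ccccc1)Cc1ccc(OCc2ccccc2)c(OCc2ccccc2)c1O[Si](C)(C)C(C)(C)C)N1C(=O)OC[C@@H]1Cc1ccccc1
F6 | step 3 | (3R)-3,7,8-tris(benzyloxy)chroman-2-one | O=C1Oc2c(ccc(OCc3ccccc3)c2OCc2ccccc2)C[C@H]1OCc1ccccc1
F7 | step 11 | (2R,3S,4S)-3,7,8-tris(benzyloxy)-2-[3,4-bis(benzyloxy)phenyl]chroman-4-yl acetate | C(c1ccccc1)Oc1ccc([C@H]2Oc3c(ccc(OCc4ccccc4)c3OCc3ccccc3)[C@H](OC(C)=O)[C@H]2OCc2ccccc2)cc1OCc1ccccc1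
F8 | step 13 | 3,4-bis(benzyloxy)phenyllithium | [Li]c1ccc(OCc2ccccc2)c(OCc2ccccc2)c1
F9 | step 13 | anti-1-[3,4-bis(benzyloxy)phenyl]-2-(benzyloxy)-3-[3,4-bis(benzyloxy)-2-hydroxyphenyl]-3-(C6 of unit 13)propan-1-ol | C(c1ccccc1)Oc1ccc([C@H](O)[C@H](OCc2ccccc2)[C@@H](c5cc6c(c(OCc7ccccc7)c5OCc5ccccc5)O[C@H](c5ccc(OCc7ccccc7)c(OCc7ccccc7)c5)[C@H](OCc5ccccc5)[C@H]6O[Si](C)(C)C(C)(C)C)c2ccc(OCc3ccccc3)c(OCc3ccccc3)c2O)cc1OCc1ccccc1
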